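**Retrosynthetic overview**
1. The C5–C1' biaryl bond is cut last (Suzuki–Miyaura). This gives a (3S)-5-bromo-6,8-dimethoxy-1,3-dimethyl-3,4-dihydroisoquinoline and 4,5-dimethoxy-2-methyl-1-naphthylboronic acid, whose second ring comes from an aryne/amide-dienolate annulation.
2. Ring B (C1, N2, C3, C4, C4a, C8a) is opened at C1=N2 to an ortho-(2-aminopropyl)acetophenone, with N2 masked as a 2-nitrobenzenesulfonamide and the C1 acetyl masked as a 1-ethoxyvinyl group.
3. Feature used: C4a and C8a are adjacent ring A carbons. C4a holds the C4–C3–N2 arm, C8a holds C1, and C8–OMe flanks C8a on its other side. This is the pattern of an aryl iodide (iodine at C8a) with one blocked ortho position (C8) and one free ortho C–H (C4a).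
4. C4a–C4 and C8a–C1 are therefore made together in one palladium/norbornene three-component reaction of 1-iodo-2,4-dimethoxybenzene, the L-alaninol-derived (S)-N-nosyl-2-methylaziridine (source of C3) and 1-ethoxyvinylboronic acid pinacol ester.
5. Ring order: ring A is bought, ring B closes by imine condensation after C5 bromination, the naphthalene is finished in a parallel branch, and the axis is made last.

Key step: step 2

Assumption: the SMILES fixes only C3 (S) and leaves the configurationally stable C5–C1' axis open. The route therefore controls C3 only, and the two atropo-diastereomers expected from the last step would be separated by chromatography.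

**Step 1**
Reactants: 1 L-alaninol; 2 2-nitrobenzenesulfonyl chloride
Product: 4 (2S)-2-methyl-1-(2-nitrophenylsulfonyl)aziridine, via N,O-bis-nosylate 3 (not isolated)
Conditions: 2 (2.2 equiv), pyridine/CH2Cl2, 0 °C to rt; then 2 M aq KOH, rt
Reagents that add atoms: none
Why: N,O-bis-sulfonylation followed by base-induced 3-exo-tet closure (Wenker-type aziridine synthesis) displaces the sulfonate at the primary CH2 only, so the (S) centre of 1 is carried over untouched.

**Step 2**
Reactants: 4 (2S)-2-methyl-1-(2-nitrophenylsulfonyl)aziridine; 5 1-iodo-2,4-dimethoxybenzene; 6 2-(1-ethoxyethenyl)-4,4,5,5-tetramethyl-1,3,2-dioxaborolane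
Product: 7 N-{(2S)-1-[2-(1-ethoxyethenyl)-3,5-dimethoxyphenyl]propan-2-yl}-2-nitrobenzenesulfonamide
Conditions: Pd(OAc)2 (10 mol %), P(2-furyl)3 (25 mol %), norbornene (2 equiv), Cs2CO3 (3 equiv), H2O (5 equiv), 4 (1.5 equiv), 6 (2 equiv), MeCN, 80 °C, argon; chromatography on Et3N-deactivated silica
Reagents that add atoms: none
Why: This is a Catellani reaction (palladium/norbornene cooperative catalysis) with an aziridine as ortho-alkylating partner and a Suzuki–Miyaura end: zerovalent palladium adds to the C–I bond of 5, norbornene inserts, and base-assisted palladation of the only free ortho C–H (the later C4a) gives the five-membered aryl–norbornyl palladacycle of divalent palladium. This electron-rich palladacycle opens 4 by SN2-type attack at the unsubstituted CH2, the tetravalent palladium species so formed reductively eliminates to make C4a–C4, and the aryl group, now substituted at both ortho positions, forces β-carbon elimination of norbornene. The arylpalladium species left at the ipso carbon (C8a) transmetalates with 6, and reductive elimination makes C8a–C1, the ethoxyvinyl group serving as a base-stable masked acetyl. No ring is closed and no stereocentre is created: the C–N bond at the methyl-bearing carbon of 4 is never broken, so its (S) centre becomes C3 unchanged. Site selectivity rests on the C2 methoxy group of 5, which blocks the second ortho position and supplies the ortho substituent needed for norbornene extrusion, and on the steric bias of the aziridine towards opening at CH2. The chemoselectivity needed is that norbornene insertion outruns direct coupling of 5 with 6 (excess norbornene, slowly transmetalating pinacol ester), and that transmetalation then outruns N-arylation of the neighbouring sulfonamide anion to a 2-methylindoline (excess 6, a small weakly donating and weakly nucleophilic phosphine, a poorly nucleophilic nosylamide).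

**Step 3**
Reactants: 7 N-{(2S)-1-[2-(1-ethoxyethenyl)-3,5-dimethoxyphenyl]propan-2-yl}-2-nitrobenzenesulfonamide
Product: 8 N-[(2S)-1-(2-acetyl-3,5-dimethoxyphenyl)propan-2-yl]-2-nitrobenzenesulfonamide
Conditions: 1 M aq HCl, THF, 0 °C to rt
Reagents that add atoms: water, O
Why: Acid-catalysed enol ether hydrolysis proceeds by C-protonation to an aryl-stabilised oxocarbenium ion that water converts into the methyl ketone, under conditions that leave the sulfonamide, the aryl methyl ethers and C3 alone.

**Step 4**
Reactants: 8 N-[(2S)-1-(2-acetyl-3,5-dimethoxyphenyl)propan-2-yl]-2-nitrobenzenesulfonamide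
Product: 9 N-[(2S)-1-(2-acetyl-6-bromo-3,5-dimethoxyphenyl)propan-2-yl]-2-nitrobenzenesulfonamide
Conditions: NBS (1.05 equiv), MeCN, 0 °C to rt, dark; aq Na2S2O3 quench
Reagents that add atoms: N-bromosuccinimide, O=C1CCC(=O)N1Br
Why: Electrophilic aromatic bromination should go to C5 (para to C8–OMe, ortho to C6–OMe and to the alkyl arm) rather than to C7, which is squeezed between two methoxy groups; the twisted, slowly enolising acetyl group should not compete, and brominating before ring closure avoids an enamine-type C1 methyl group.

**Step 5**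
Reactants: 9 N-[(2S)-1-(2-acetyl-6-bromo-3,5-dimethoxyphenyl)propan-2-yl]-2-nitrobenzenesulfonamide
Product: 11 (3S)-5-bromo-6,8-dimethoxy-1,3-dimethyl-3,4-dihydroisoquinoline, via amino ketone 10 (not isolated)
Conditions: PhSH (1.3 equiv), K2CO3 (3 equiv), DMF, rt to 50 °C; acid–base extraction (1 M aq HCl, then aq NH3)
Reagents that add atoms: none
Why: Fukuyama deprotection (thiolate attack on the nitroarene, Meisenheimer adduct, loss of SO2) frees the primary amine, which condenses 6-exo-trig with the ortho acetyl group to the conjugated cyclic imine without touching C3; closing ring B here removes the N–H that could otherwise be arylated at C5 under palladium in step 11.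

**Step 6**
Reactants: 12 3,3-dimethylacryloyl chloride
Product: 13 N,N-diethyl-3-methylbut-2-enamide
Conditions: Et2NH (1.1 equiv), 2 M aq NaOH, CH2Cl2, 0 °C to rt
Reagents that add atoms: diethylamine, CCNCC
Why: Schotten–Baumann acylation of a secondary amine by an acid chloride is reliable, and any double-bond isomer would give the same dienolate in the next step.

**Step 7**
Reactants: 13 N,N-diethyl-3-methylbut-2-enamide; 14 3-bromoanisole
Product: 17 8-methoxy-3-methylnaphthalen-1-ol, via lithium dienolate 15 (not isolated), via 3-methoxybenzyne 16 (not isolated)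
Conditions: LiN(i-Pr)2 (3.5 equiv), THF, −78 °C, add 13, then 14, −78 °C to rt; 1 M aq HCl quench
Reagents that add atoms: none
Why: In this aryne annulation with an amide dienolate the base removes a γ-proton of 13 and the proton of 14 between OMe and Br (then LiBr is lost); the γ-carbon of 15 adds to the aryne carbon meta to methoxy, and the aryl anion thus placed ortho to methoxy attacks the amide carbonyl with loss of LiNEt2, so that after tautomerisation the hydroxyl sits peri to the methoxy group.

**Step 8**
Reactants: 17 8-methoxy-3-methylnaphthalen-1-ol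
Product: 18 1,8-dimethoxy-3-methylnaphthalene
Conditions: MeI (2 equiv), K2CO3 (3 equiv), DMF, rt to 40 °C
Reagents that add atoms: iodomethane, CI
Why: Williamson ether synthesis on the naphtholate in a polar aprotic solvent overcomes the peri hydrogen bond of the hydroxyl group.

**Step 9**
Reactants: 18 1,8-dimethoxy-3-methylnaphthalene
Product: 19 1-bromo-4,5-dimethoxy-2-methylnaphthalene
Conditions: NBS (1.0 equiv), MeCN, −20 °C to 0 °C, dark
Reagents that add atoms: N-bromosuccinimide, O=C1CCC(=O)N1Br
Why: Electrophilic aromatic bromination should prefer the α-position activated by both a para methoxy and an ortho methyl group over the other para-to-methoxy α-position, which lacks the methyl activation.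

**Step 10**
Reactants: 19 1-bromo-4,5-dimethoxy-2-methylnaphthalene
Product: 21 (4,5-dimethoxy-2-methylnaphthalen-1-yl)boronic acid, via aryllithium 20 (not isolated)
Conditions: n-BuLi (1.1 equiv), THF, −78 °C; B(Oi-Pr)3 (2 equiv), −78 °C to rt; 1 M aq HCl
Reagents that add atoms: triisopropyl borate, CC(C)OB(OC(C)C)OC(C)C; water, O
Why: Bromine–lithium exchange, trapping of the aryllithium with a borate ester and hydrolysis is the standard route to hindered arylboronic acids, and the methyl ethers tolerate it.

**Step 11**
Reactants: 11 (3S)-5-bromo-6,8-dimethoxy-1,3-dimethyl-3,4-dihydroisoquinoline; 21 (4,5-dimethoxy-2-methylnaphthalen-1-yl)boronic acid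
Product: 22 O-methylancistrocladinine
Conditions: Pd(OAc)2 (5 mol %), SPhos (10 mol %), K3PO4 (3 equiv), 21 (1.5 equiv), toluene/H2O (10:1), 100 °C, argon
Reagents that add atoms: none
Why: Suzuki–Miyaura coupling with a bulky electron-rich dialkylbiarylphosphine is the established way to biaryls with four ortho substituents; the tied-back ring B offers no N–H and less bulk than the open chain, the mild base leaves C3 untouched, and the axis forms without control (see assumption).

**Compound list**
1 | L-alaninol, (2S)-2-aminopropan-1-ol | C[C@H](N)CO | starting material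
2 | 2-nitrobenzenesulfonyl chloride | O=S(=O)(Cl)c1ccccc1[N+](=O)[O-] | starting material
3 | (2S)-2-{[(2-nitrophenyl)sulfonyl]amino}propyl 2-nitrobenzenesulfonate (N,O-bis-nosylate) | C[C@H](NS(=O)(=O)c1ccccc1[N+](=O)[O-])COS(=O)(=O)c1ccccc1[N+](=O)[O-] | intermediate
4 | (2S)-2-methyl-1-(2-nitrophenylsulfonyl)aziridine | C[C@H]1CN1S(=O)(=O)c1ccccc1[N+](=O)[O-] | intermediate
5 | 1-iodo-2,4-dimethoxybenzene | COc1ccc(I)c(OC)c1 | starting material
6 | 2-(1-ethoxyethenyl)-4,4,5,5-tetramethyl-1,3,2-dioxaborolane | CCOC(=C)B1OC(C)(C)C(C)(C)O1 | starting material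
7 | N-{(2S)-1-[2-(1-ethoxyethenyl)-3,5-dimethoxyphenyl]propan-2-yl}-2-nitrobenzenesulfonamide | COc1cc(OC)c(C(=C)OCC)c(C[C@H](C)NS(=O)(=O)c2ccccc2[N+](=O)[O-])c1 | intermediate
8 | N-[(2S)-1-(2-acetyl-3,5-dimethoxyphenyl)propan-2-yl]-2-nitrobenzenesulfonamide | COc1cc(OC)c(C(C)=O)c(C[C@H](C)NS(=O)(=O)c2ccccc2[N+](=O)[O-])c1 | intermediate
9 | N-[(2S)-1-(2-acetyl-6-bromo-3,5-dimethoxyphenyl)propan-2-yl]-2-nitrobenzenesulfonamide | COc1cc(OC)c(C(C)=O)c(C[C@H](C)NS(=O)(=O)c2ccccc2[N+](=O)[O-])c1Br | intermediate
10 | 1-{2-[(2S)-2-aminopropyl]-3-bromo-4,6-dimethoxyphenyl}ethan-1-one (amino ketone) | COc1cc(OC)c(C(C)=O)c(C[C@H](C)N)c1Br | intermediate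
11 | (3S)-5-bromo-6,8-dimethoxy-1,3-dimethyl-3,4-dihydroisoquinoline | COc1cc(OC)c(Br)c2c1C(C)=N[C@@H](C)C2 | intermediate
12 | 3,3-dimethylacryloyl chloride | CC(C)=CC(Cl)=O | starting material
13 | N,N-diethyl-3-methylbut-2-enamide | CCN(CC)C(=O)C=C(C)C | intermediate
14 | 3-bromoanisole | COc1cccc(Br)c1 | starting material
15 | lithium 1-(diethylamino)-3-methylbuta-1,3-dien-1-olate (lithium dienolate of 13) | [Li+].C=C(C)C=C([O-])N(CC)CC | intermediate
16 | 3-methoxybenzyne (1,2-didehydro-3-methoxybenzene) | COC1=CC=CC#C1 | intermediate
17 | 8-methoxy-3-methylnaphthalen-1-ol | Cc1cc(O)c2c(OC)cccc2c1 | intermediate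
18 | 1,8-dimethoxy-3-methylnaphthalene | COc1cc(C)cc2cccc(OC)c12 | intermediate
19 | 1-bromo-4,5-dimethoxy-2-methylnaphthalene | COc1cc(C)c(Br)c2cccc(OC)c12 | intermediate
20 | (4,5-dimethoxy-2-methylnaphthalen-1-yl)lithium (aryllithium) | [Li]c1c(C)cc(OC)c2c(OC)cccc12 | intermediate
21 | (4,5-dimethoxy-2-methylnaphthalen-1-yl)boronic acid | COc1cc(C)c(B(O)O)c2cccc(OC)c12 | intermediate
22 | O-methylancistrocladinine, (3S)-5-(4,5-dimethoxy-2-methylnaphthalen-1-yl)-6,8-dimethoxy-1,3-dimethyl-3,4-dihydroisoquinoline | COc1cc(OC)c(-c2c(C)cc(OC)c3c(OC)cccc23)c2c1C(C)=N[C@@H](C)C2 | target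

**Totals**
Total step count: 11.
Longest linear sequence: 6 steps (1, 2, 3, 4, 5, 11 from L-alaninol; equally 6, 7, 8, 9, 10, 11 from 3,3-dimethylacryloyl chloride).

**Steps most likely to fail**

*Step 2.*
- What may go wrong: the ipso arylpalladium intermediate may be captured by the neighbouring sulfonamide nitrogen (ring closure to an indoline) before it transmetalates. The iodide may couple with the boronate before norbornene has inserted. The activated aziridine may be used up by base, water or its own sulfonamide product.
- Fallback: it sets out from 1 and comes back at 11, bypassing steps 2–5. The two ring A bonds are made one after the other by classical chemistry.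
- Route: Boc2O converts 1 into tert-butyl N-[(2S)-1-hydroxypropan-2-yl]carbamate F1. TsCl and powdered KOH in THF give, through (2S)-2-[(tert-butoxycarbonyl)amino]propyl 4-methylbenzenesulfonate F2, tert-butyl (2S)-2-methylaziridine-1-carboxylate F3. Purchased 3,5-dimethoxyphenylmagnesium chloride with CuBr·SMe2 (cat.) in THF at −30 °C opens F3 at its CH2 to tert-butyl N-[(2S)-1-(3,5-dimethoxyphenyl)propan-2-yl]carbamate F4. HCl in dioxane frees (2S)-1-(3,5-dimethoxyphenyl)propan-2-amine F5. Ac2O/Et3N gives N-[(2S)-1-(3,5-dimethoxyphenyl)propan-2-yl]acetamide F6. NBS in MeCN brominates ortho to the side chain and para to a methoxy group to N-[(2S)-1-(2-bromo-3,5-dimethoxyphenyl)propan-2-yl]acetamide F7. Bischler–Napieralski cyclisation (POCl3, MeCN, reflux) at the only free ortho position then closes ring B to 11.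

*Step 11.*
- What may go wrong: transmetalation and reductive elimination at an axis with four ortho substituents are slow. Protodeboronation of the electron-rich boronic acid and hydrodebromination of the bromide may therefore overtake the coupling.
- Fallback: it sets out from 19 and 11 and comes back at 22, making step 10 unnecessary. The boron nucleophile and the aqueous base are given up for an anhydrous Negishi coupling.
- Route: bromide 19 is lithiated to 20 as in step 10 and transmetalated with ZnCl2 in THF to chloro(4,5-dimethoxy-2-methylnaphthalen-1-yl)zinc F8. F8 is coupled with 11 using Pd2(dba)3/RuPhos in THF at 70 °C. The arylzinc reagent is not basic enough to deprotonate the C1 methyl group of the imine.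

*Step 7.*
- What may go wrong: the aryne may be intercepted by diisopropylamine or its lithium amide. It may be generated out of step with the dienolate. The dienolate may also react through its α-carbon, all of which erode the annulation.
- Fallback: it sets out from 14 and comes back at 17. The aryne is avoided altogether.
- Route: 14 is lithiated between OMe and Br with LiN(i-Pr)2 in THF held at −78 °C, where (2-bromo-6-methoxyphenyl)lithium F9 should not yet lose LiBr. Trapping with diethylcarbamoyl chloride gives 2-bromo-N,N-diethyl-6-methoxybenzamide F10. Stille coupling with tributyl(2-methylallyl)stannane (Pd(PPh3)4, toluene, 110 °C) gives N,N-diethyl-2-methoxy-6-(2-methylprop-2-en-1-yl)benzamide F11. LiN(i-Pr)2 in THF (−78 °C to rt) removes a benzylic–allylic proton, and the allyl anion closes through its terminal carbon onto the amide carbonyl with loss of LiNEt2 (anionic annulation of an ortho-allylbenzamide), giving 17 after tautomerisation.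

**Further compounds**
F1 | step 2 | tert-butyl N-[(2S)-1-hydroxypropan-2-yl]carbamate | C[C@H](NC(=O)OC(C)(C)C)CO
F2 | step 2 | (2S)-2-[(tert-butoxycarbonyl)amino]propyl 4-methylbenzenesulfonate | C[C@H](NC(=O)OC(C)(C)C)COS(=O)(=O)c1ccc(C)cc1
F3 | step 2 | tert-butyl (2S)-2-methylaziridine-1-carboxylate | C[C@H]1CN1C(=O)OC(C)(C)C
F4 | step 2 | tert-butyl N-[(2S)-1-(3,5-dimethoxyphenyl)propan-2-yl]carbamate | COc1cc(OC)cc(C[C@H](C)NC(=O)OC(C)(C)C)c1
F5 | step 2 | (2S)-1-(3,5-dimethoxyphenyl)propan-2-amine | COc1cc(OC)cc(C[C@H](C)N)c1
F6 | step 2 | N-[(2S)-1-(3,5-dimethoxyphenyl)propan-2-yl]acetamide | COc1cc(OC)cc(C[C@H](C)NC(C)=O)c1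
F7 | step 2 | N-[(2S)-1-(2-bromo-3,5-dimethoxyphenyl)propan-2-yl]acetamide | COc1cc(OC)c(Br)c(C[C@H](C)NC(C)=O)c1
F8 | step 11 | chloro(4,5-dimethoxy-2-methylnaphthalen-1-yl)zinc | Cl[Zn]c1c(C)cc(OC)c2c(OC)cccc12
F9 | step 7 | (2-bromo-6-methoxyphenyl)lithium | [Li]c1c(Br)cccc1OC
F10 | step 7 | 2-bromo-N,N-diethyl-6-methoxybenzamide | CCN(CC)C(=O)c1c(Br)cccc1OC
F11 | step 7 | N,N-diethyl-2-methoxy-6-(2-methylprop-2-en-1-yl)benzamide | CCN(CC)C(=O)c1c(CC(C)=C)cccc1OC
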